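## The problem

Target 26 is a 3-hydroxy-4-aryl-2(5H)-furanone, numbered here O1, C2 (lactone carbonyl), C3 (enol carbon), C4 (carbon bearing the 4-hydroxyphenyl ring) and C5. C5 is fully substituted: it carries O1, a methyl ester, C4 and a benzylic methylene. That methylene is attached to C5' of a 2,3-dihydrobenzofuran whose C2' bears a 2-hydroxypropan-2-yl group. There are two stereocentres, C5 (R) and C2' (S), separated by a methylene and a benzene ring. Neither can steer the other, and an error at either gives a diastereomer that will be hard to remove, so each needs its own reliable source of chirality. C5 has no hydrogen and therefore has to be made by a C–C bond formation under absolute control. The fragile groups are the acidic, oxidisable enol at C3, the ester and lactone that share C5 (base opens or cleaves them), the free phenol, and the tertiary carbinol next to the aryl ether oxygen, which dehydrates or ring-expands to a chromanol under protic acid. The enabling feature is that C5, with O1, the ester carbon and the arylmethyl group, is the alpha-carbon of an aryllactic acid. That skeleton and its oxygen-bearing centre are available from tyrosine, and a fully substituted alpha-hydroxy-acid carbon is what the enolate of a 2-tert-butyl-1,3-dioxolan-4-one delivers. C4 then has to be the electrophile, which an aromatic aldehyde carbon provides.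

## Retrosynthesis

**Protecting groups.** Target 26 is traced back to bis-benzyl ether 25 and its triethylsilyl ether 24. Benzyl masks both acidic hydroxyls (phenol and C3 enol) and comes off together in a neutral final hydrogenolysis. The silyl ether on the tertiary carbinol is needed because that hydroxyl would otherwise compete in the one O-acylation of the route. Only two mild deprotections are then asked of the end game.

**Butenolide ring.** The ring of 24 is opened at C3=C4 and at O1–C2, giving the phosphonoacetate ester 23, which comes from alpha-hydroxy-beta-keto ester 17 and phosphono acid 22. An intramolecular Horner–Wadsworth–Emmons closure is preferred to an ester-enolate aldol condensation because olefination of the ketone is irreversible. An ester enolate could instead be diverted into a Dieckmann reaction with the C5 methyl ester. Acid 22 is a three-step reagent from triethyl phosphonoacetate 18 through diazo compound 19, benzyl alcohol 20 and ester 21.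

**Oxidation level and acetal release.** Ketol 17 comes from diol ester 16 by oxidation of the benzylic carbinol, and 16 from aldol adduct 15 by methanolysis of the acetal ring. Methanolysis is placed before oxidation so that methoxide never meets a non-enolisable beta-keto ester, which would invite retro-Claisen cleavage. The forward steps must spare the C4–C5 bond and the silyl ether.

**C4–C5 bond (key disconnection).** Adduct 15 is cut between C4 and C5 into dioxolanone 13 and 4-(benzyloxy)benzaldehyde 14. Compared with a biomimetic pyruvate-type aldol (C4 nucleophile, C5 electrophile), this polarity places the stereochemical burden on a rigid five-membered enolate with one large blocking group. The precursor has no quaternary centre and its only ring stereocentre is relayed from the chiral pool. The forward reaction must add to the aldehyde anti to the tert-butyl group without retro-aldol reversal.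

**Temporary acetal.** Dioxolanone 13 comes from dihydroxy acid 10 and pivalaldehyde 11 through the persilylated derivative 12. A silyl triflate-catalysed acetalisation is chosen over the protic-acid method because it spares the tertiary carbinol and leaves it silylated in the same operation. The forward step must give the cis acetal, since the (2S) acetal carbon is the only stereo-information left once the enolate forms.

**Dihydrofuran ring and C2'.** Acid 10 is opened at O1'–C2' to epoxy phenol 8, reached from silyl ether 7, itself the Shi epoxide of prenyl arene 6 (the silyl ether of phenol 5). Base-mediated 5-exo opening of a trisubstituted epoxide is the standard entry to 2-(2-hydroxypropan-2-yl)dihydrobenzofurans. It needs reagent control only in the epoxidation, and the ring closure inverts C2' cleanly. Methyl ester 9 is the cyclised intermediate that is saponified to 10.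

**Aryl–prenyl bond and chiral pool.** Phenol 5 is cut at the aryl–CH2 bond into iodide 3 and prenylstannane 4. A cross-coupling is chosen over direct phenol C-prenylation, which gives O- and poly-alkylation. Iodide 3 is the methyl ester of hydroxy acid 2, made from commercial 3-iodo-L-tyrosine 1 by nitrous acid deamination with retention. The starting material thus supplies the aryl ring, the three-carbon acid chain, the (S)-carbinol and the iodine handle.

## Roads not taken

**Alternative 1:** The dihydrofuran O1'–C2' bond would be formed last, on a complete bis-benzylated butenolide. Its ortho side chain is an (E)-allylic methyl carbonate, as in methyl (2R)-4-(benzyloxy)-3-[4-(benzyloxy)phenyl]-2-({4-hydroxy-3-[(2E)-4-(methoxycarbonyloxy)-3-methylbut-2-en-1-yl]phenyl}methyl)-5-oxo-2,5-dihydrofuran-2-carboxylate A1.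

- Forward key step: Pd2(dba)3 (a zerovalent palladium source) with the C2-symmetric diphosphine from trans-1,2-diaminocyclohexane and 2-(diphenylphosphino)benzoic acid ionises the carbonate. The phenoxide attacks the internal allyl carbon to give the 2'-isopropenyl dihydrobenzofuran A2.
- Merits: C2' is set by a catalyst at the end, ring size fixes the regiochemistry, no tertiary alcohol has to be protected, and either C2' epimer is available from one late intermediate.
- Weak points: A2 still needs a Markovnikov hydration of the isopropenyl group before hydrogenolysis. The (E)-allylic carbonate demands a selective terminal oxidation of a prenyl group. Enantioselection for five-ring closure onto a 2-methyl-substituted allyl unit is less dependable than for chromans. The alternative also says nothing about C5, which is the harder centre.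
- Comparison: it is better in flexibility and avoids both tin and the silyl group. The chosen plan sets against this that its key step solves the quaternary centre, and that C2' is fixed on a small early intermediate where optical purity can be checked and raised.

**Alternative 2:** No skeletal bond is cut. The C2'–C3' double bond of the flat benzofuran methyl 2-(2-hydroxypropan-2-yl)-1-benzofuran-5-carboxylate A3 would be hydrogenated to dihydrobenzofuran ester A4.

- Forward key step: hydrogenation with a chiral ruthenium N-heterocyclic carbene catalyst generated from Ru(cod)(2-methylallyl)2.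
- Merits: A3 is trivially assembled by alkynylation and cyclisation of an iodophenol, the stereo-defining step is catalytic and atom-economical, and it is likely to give higher optical purity at C2' than an epoxidation.
- Weak points: the bulky, furfuryl-type tertiary carbinol at C2 is prone to hydrogenolysis and lies outside the usual 2-alkyl and 2-aryl substrates. The ester of A4 must then be grown by three carbons into an aryllactic acid, which costs a second asymmetric step for the carbinol carbon. C5 is again left open.
- Comparison: it is cleaner and probably more selective for C2'. The chosen plan sets against this that tyrosine supplies the whole acid chain with its (S)-centre, so only one reagent-controlled step is needed and no homologation.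

**Alternative 3:** The C5–CH2 bond would be cut.

- Forward key step: the C5 anion of the O-benzylated C5–H butenolide ester A5 would be alkylated by benzylic bromide A6 under a chiral N-spiro binaphthyl quaternary ammonium phase-transfer catalyst. The product is bis-benzyl ether A7, which is identical with compound 25.
- Merits: this is the shortest and most convergent road. One bond creates the quaternary centre and it meets the chosen route at the penultimate compound.
- Weak points: the nucleophile is an ambident 2-oxidofuran-type dienolate (C5, C3 and oxygen can all react). Face discrimination of such a flat, fully substituted anion by an ion-paired ammonium has no close precedent, so the sense and level of induction would have to be found. A6 is an electron-rich benzylic bromide that still needs its own asymmetric synthesis and must survive aqueous hydroxide alongside a methyl ester.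
- Comparison: in step count it is clearly better. The chosen plan sets against this a C5 configuration that follows from a relay of known sense from a chiral-pool centre, with every step of a known reaction type.

Key step: step 8

Assumption: the carbinol carbon made in step 8 is carried as a mixture of epimers through steps 8 and 9 because it becomes a ketone in step 10. Compound names use systematic numbering, in which the quaternary carbon (C5 in the text) is C2 of the 5-oxo-2,5-dihydrofuran.

## Route

Step 1
Reactants: 1 3-iodo-L-tyrosine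
Product: 2 (2S)-2-hydroxy-3-(4-hydroxy-3-iodophenyl)propanoic acid
Conditions: NaNO2, 1 M H2SO4 (aq), 0 °C → rt
Reagents that add atoms: water, O
Why: Nitrous acid deamination of an alpha-amino acid; the diazonium is displaced by the neighbouring carboxylate to an alpha-lactone that water opens, so two inversions give net retention and the (S)-centre is kept.

Step 2
Reactants: 2 (2S)-2-hydroxy-3-(4-hydroxy-3-iodophenyl)propanoic acid
Product: 3 methyl (2S)-2-hydroxy-3-(4-hydroxy-3-iodophenyl)propanoate
Conditions: MeOH, H2SO4 (cat.), reflux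
Reagents that add atoms: methanol, CO
Why: Fischer esterification; the ester makes the following intermediates organic-soluble and the carbinol centre is not touched under acid.

Step 3
Reactants: 3 methyl (2S)-2-hydroxy-3-(4-hydroxy-3-iodophenyl)propanoate; 4 tributyl(3-methylbut-2-en-1-yl)stannane
Product: 5 methyl (2S)-2-hydroxy-3-[4-hydroxy-3-(3-methylbut-2-en-1-yl)phenyl]propanoate
Conditions: Pd(PPh3)4 (5 mol%), DMF, 90 °C
Reagents that add atoms: none
Why: Stille coupling under neutral conditions that tolerate the free phenol, alcohol and ester; reductive elimination from the aryl(prenyl)palladium intermediate at the unsubstituted allyl terminus should give the linear prenyl arene.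

Step 4
Reactants: 5 methyl (2S)-2-hydroxy-3-[4-hydroxy-3-(3-methylbut-2-en-1-yl)phenyl]propanoate
Product: 6 methyl (2S)-3-[4-(tert-butyldimethylsilyloxy)-3-(3-methylbut-2-en-1-yl)phenyl]-2-hydroxypropanoate
Conditions: TBSCl (1.05 equiv), imidazole, CH2Cl2, 0 °C
Reagents that add atoms: tert-butyldimethylsilyl chloride, CC(C)(C)[Si](C)(C)Cl
Why: Silylation of the more acidic and more accessible phenol in preference to the deactivated alpha-hydroxy ester hydroxyl; the aryl silyl ether shields the phenol from the oxidant of step 5 and is stable at its pH.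

Step 5
Reactants: 6 methyl (2S)-3-[4-(tert-butyldimethylsilyloxy)-3-(3-methylbut-2-en-1-yl)phenyl]-2-hydroxypropanoate
Product: 7 methyl (2S)-3-{4-(tert-butyldimethylsilyloxy)-3-[((2R)-3,3-dimethyloxiran-2-yl)methyl]phenyl}-2-hydroxypropanoate
Conditions: 1,2:4,5-di-O-isopropylidene-β-D-erythro-2,3-hexodiulo-2,6-pyranose (D-fructose-derived ketone, 30 mol%), Oxone (2KHSO5·KHSO4·K2SO4), K2CO3, Bu4NHSO4 (cat.), MeCN/CH2(OMe)2, aq. Na2B4O7/Na2EDTA buffer, 0 °C
Reagents that add atoms: potassium peroxymonosulfate (active part of Oxone), [K+].[O-]S(=O)(=O)OO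
Why: Shi epoxidation of a trisubstituted olefin through the chiral dioxirane and a spiro transition state; the D-fructose-derived ketone is expected to deliver oxygen to the face that gives (R) at the epoxide CH of a 2-methyl-2-alkene, and the electron-rich alkene reacts faster than the free secondary alcohol.

Step 6
Reactants: 7 methyl (2S)-3-{4-(tert-butyldimethylsilyloxy)-3-[((2R)-3,3-dimethyloxiran-2-yl)methyl]phenyl}-2-hydroxypropanoate
Product: 10 (2S)-2-hydroxy-3-[(2S)-2-(2-hydroxypropan-2-yl)-2,3-dihydro-1-benzofuran-5-yl]propanoic acid, via epoxy phenol 8 (not isolated), via dihydrobenzofuran methyl ester 9 (not isolated)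
Conditions: K2CO3 (0.5 equiv), MeOH, rt; then LiOH, H2O, rt; 1 M HCl to pH 3
Reagents that add atoms: lithium hydroxide, [Li+].[OH-]
Why: Methoxide cleaves the aryl silyl ether and the phenoxide opens the epoxide at its less substituted carbon in a 5-exo-tet closure with inversion, which sets C2' as (S) and frees the tertiary carbinol; saponification then gives the acid, and the basic medium avoids the acid-promoted 6-endo route to a chromanol.

Step 7
Reactants: 10 (2S)-2-hydroxy-3-[(2S)-2-(2-hydroxypropan-2-yl)-2,3-dihydro-1-benzofuran-5-yl]propanoic acid; 11 pivalaldehyde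
Product: 13 (2S,5S)-2-tert-butyl-5-({(2S)-2-[2-(triethylsilyloxy)propan-2-yl]-2,3-dihydro-1-benzofuran-5-yl}methyl)-1,3-dioxolan-4-one, via tris(triethylsilyl) derivative 12 (not isolated)
Conditions: Et3SiOTf (3.3 equiv), 2,6-lutidine, CH2Cl2, −78 → 0 °C; evaporate, pentane, filter; then 11, Me3SiOTf (10 mol%), CH2Cl2, −78 → −30 °C; pyridine quench
Reagents that add atoms: triethylsilyl trifluoromethanesulfonate, CC[Si](CC)(CC)OS(=O)(=O)C(F)(F)F
Why: Exhaustive silylation gives the silyl ether/silyl ester pair, which condenses with pivalaldehyde under silyl triflate catalysis (silyl-transfer acetalisation of alpha-silyloxy silyl esters) with loss of disiloxane; the low-temperature closure should favour the cis (2S,5S) acetal, and the tertiary carbinol stays as its silyl ether without meeting protic acid.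

Step 8
Reactants: 13 (2S,5S)-2-tert-butyl-5-({(2S)-2-[2-(triethylsilyloxy)propan-2-yl]-2,3-dihydro-1-benzofuran-5-yl}methyl)-1,3-dioxolan-4-one; 14 4-(benzyloxy)benzaldehyde
Product: 15 (2S,5R)-5-{[4-(benzyloxy)phenyl](hydroxy)methyl}-2-tert-butyl-5-({(2S)-2-[2-(triethylsilyloxy)propan-2-yl]-2,3-dihydro-1-benzofuran-5-yl}methyl)-1,3-dioxolan-4-one (mixture of carbinol epimers)
Conditions: LiN(iPr)2 (1.1 equiv), THF, −78 °C; then 14, −78 °C; AcOH/THF quench at −78 °C
Reagents that add atoms: none
Why: LiN(iPr)2 removes the proton at C5 of 13 and gives a planar lithium enolate in which the lactate centre is erased and the (S) acetal carbon is the only stereogenic atom left in the ring. The enolate carbon adds to the aldehyde carbon of 14 through a closed lithium-bridged transition state and forms the C4–C5 bond; no ring is closed. The closest known reaction type is the aldol addition of 2-tert-butyl-1,3-dioxolan-4-one enolates used for self-regeneration of stereocentres, applied here to a 5-arylmethyl member of the class. The new quaternary centre is controlled by the tert-butyl group on the acetal carbon, which blocks its own face of the five-membered enolate so that the aldehyde enters trans to it and takes the place of the former hydrogen (overall retention; the descriptor becomes 5R through a priority change). The carbinol centre at C4 is not controlled and need not be, since step 10 oxidises it. The step needs diastereofacial selectivity at C5, C- rather than O-attack and survival of the adduct: the first rests on the tert-butyl acetal and is independent of the remote C2' centre, the second on the hard aldehyde electrophile, and the third on keeping enolate and aldolate at −78 °C and protonating with acetic acid before warming so that retro-aldol cleavage and acyl transfer cannot set in. Because the side-chain hydroxyl is silylated, one equivalent of base suffices and no second alkoxide is present.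

Step 9
Reactants: 15 (2S,5R)-5-{[4-(benzyloxy)phenyl](hydroxy)methyl}-2-tert-butyl-5-({(2S)-2-[2-(triethylsilyloxy)propan-2-yl]-2,3-dihydro-1-benzofuran-5-yl}methyl)-1,3-dioxolan-4-one
Product: 16 methyl (2R)-3-[4-(benzyloxy)phenyl]-2,3-dihydroxy-2-({(2S)-2-[2-(triethylsilyloxy)propan-2-yl]-2,3-dihydro-1-benzofuran-5-yl}methyl)propanoate (mixture of C3 epimers)
Conditions: NaOMe (0.2 equiv), MeOH, 0 °C
Reagents that add atoms: methanol, CO
Why: Methanolysis of the activated acetal-lactone carbonyl; the hemiacetal alkoxide collapses with loss of pivalaldehyde and uncovers the tertiary hydroxyl and the methyl ester of the target without touching C5, while catalytic base at 0 °C keeps retro-aldol cleavage slow and the tertiary silyl ether intact.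

Step 10
Reactants: 16 methyl (2R)-3-[4-(benzyloxy)phenyl]-2,3-dihydroxy-2-({(2S)-2-[2-(triethylsilyloxy)propan-2-yl]-2,3-dihydro-1-benzofuran-5-yl}methyl)propanoate
Product: 17 methyl (2R)-3-[4-(benzyloxy)phenyl]-2-hydroxy-3-oxo-2-({(2S)-2-[2-(triethylsilyloxy)propan-2-yl]-2,3-dihydro-1-benzofuran-5-yl}methyl)propanoate
Conditions: IBX (2-iodoxybenzoic acid), DMSO, rt
Reagents that add atoms: none
Why: IBX oxidation of the secondary benzylic alcohol; this oxidant converts 1,2-diols into alpha-ketols without glycol cleavage and leaves the tertiary hydroxyl alone, so both carbinol epimers converge on one ketone.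

Step 11
Reactants: 18 triethyl phosphonoacetate
Product: 19 ethyl 2-diazo-2-(diethoxyphosphoryl)acetate
Conditions: 4-acetamidobenzenesulfonyl azide, DBU, MeCN, 0 °C → rt
Reagents that add atoms: 4-acetamidobenzenesulfonyl azide, CC(=O)Nc1ccc(cc1)S(=O)(=O)N=[N+]=[N-]
Why: Regitz diazo transfer to a doubly activated methylene; the phosphonate-ester carbanion attacks the terminal azide nitrogen and the sulfonamide is expelled.

Step 12
Reactants: 19 ethyl 2-diazo-2-(diethoxyphosphoryl)acetate; 20 benzyl alcohol
Product: 21 ethyl 2-(benzyloxy)-2-(diethoxyphosphoryl)acetate (racemic)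
Conditions: Rh2(OAc)4 (1 mol%), toluene, 80 °C
Reagents that add atoms: none
Why: Rh2(OAc)4 converts the diazo compound into a rhodium carbenoid that inserts into the O–H bond of the alcohol, the standard entry to alpha-alkoxy phosphonoacetates.

Step 13
Reactants: 21 ethyl 2-(benzyloxy)-2-(diethoxyphosphoryl)acetate
Product: 22 2-(benzyloxy)-2-(diethoxyphosphoryl)acetic acid (racemic)
Conditions: NaOH (1.05 equiv), EtOH/H2O, 0 °C → rt; then 1 M HCl
Reagents that add atoms: sodium hydroxide, [Na+].[OH-]
Why: Selective saponification; the carboxylic ester is hydrolysed far faster than the phosphonate diethyl ester.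

Step 14
Reactants: 17 methyl (2R)-3-[4-(benzyloxy)phenyl]-2-hydroxy-3-oxo-2-({(2S)-2-[2-(triethylsilyloxy)propan-2-yl]-2,3-dihydro-1-benzofuran-5-yl}methyl)propanoate; 22 2-(benzyloxy)-2-(diethoxyphosphoryl)acetic acid
Product: 23 methyl (2R)-2-{[2-(benzyloxy)-2-(diethoxyphosphoryl)acetyl]oxy}-3-[4-(benzyloxy)phenyl]-3-oxo-2-({(2S)-2-[2-(triethylsilyloxy)propan-2-yl]-2,3-dihydro-1-benzofuran-5-yl}methyl)propanoate (mixture at the phosphonate carbon)
Conditions: DCC, DMAP (cat.), CH2Cl2, 0 °C → rt
Reagents that add atoms: none
Why: Steglich esterification; carbodiimide-activated phosphonoacetic acids acylate hindered tertiary alcohols, plausibly through a phosphono ketene, and the only free hydroxyl is the one on the quaternary carbon because the side-chain carbinol is silylated.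

Step 15
Reactants: 23 methyl (2R)-2-{[2-(benzyloxy)-2-(diethoxyphosphoryl)acetyl]oxy}-3-[4-(benzyloxy)phenyl]-3-oxo-2-({(2S)-2-[2-(triethylsilyloxy)propan-2-yl]-2,3-dihydro-1-benzofuran-5-yl}methyl)propanoate
Product: 24 methyl (2R)-4-(benzyloxy)-3-[4-(benzyloxy)phenyl]-5-oxo-2-({(2S)-2-[2-(triethylsilyloxy)propan-2-yl]-2,3-dihydro-1-benzofuran-5-yl}methyl)-2,5-dihydrofuran-2-carboxylate
Conditions: LiCl, DBU, MeCN, rt → 50 °C
Reagents that add atoms: none
Why: Intramolecular Horner–Wadsworth–Emmons reaction under Masamune–Roush conditions; the lithium-chelated phosphonate carbanion adds to the neighbouring aryl ketone in a five-membered closure and the oxaphosphetane collapses irreversibly to the C3=C4 bond, while the quaternary carbon has no hydrogen and cannot epimerise.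

Step 16
Reactants: 24 methyl (2R)-4-(benzyloxy)-3-[4-(benzyloxy)phenyl]-5-oxo-2-({(2S)-2-[2-(triethylsilyloxy)propan-2-yl]-2,3-dihydro-1-benzofuran-5-yl}methyl)-2,5-dihydrofuran-2-carboxylate
Product: 25 methyl (2R)-4-(benzyloxy)-3-[4-(benzyloxy)phenyl]-2-{[(2S)-2-(2-hydroxypropan-2-yl)-2,3-dihydro-1-benzofuran-5-yl]methyl}-5-oxo-2,5-dihydrofuran-2-carboxylate
Conditions: HF·pyridine, THF/pyridine, 0 °C → rt
Reagents that add atoms: none
Why: Fluoride-driven cleavage of the tertiary triethylsilyl ether in a buffered, weakly acidic medium that does not ionise the tertiary carbinol and leaves the benzyl ethers, ester and lactone alone.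

Step 17
Reactants: 25 methyl (2R)-4-(benzyloxy)-3-[4-(benzyloxy)phenyl]-2-{[(2S)-2-(2-hydroxypropan-2-yl)-2,3-dihydro-1-benzofuran-5-yl]methyl}-5-oxo-2,5-dihydrofuran-2-carboxylate
Product: 26 methyl (2R)-4-hydroxy-3-(4-hydroxyphenyl)-2-{[(2S)-2-(2-hydroxypropan-2-yl)-2,3-dihydro-1-benzofuran-5-yl]methyl}-5-oxo-2,5-dihydrofuran-2-carboxylate
Conditions: H2 (1 atm), Pd/C (10%), EtOAc/MeOH, rt
Reagents that add atoms: none
Why: Hydrogenolysis of the aryl benzyl ether and the enol benzyl ether under neutral conditions; the tetrasubstituted, conjugated ring double bond and the non-benzylic C2'–O bond are not expected to react.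

## Compound list

1 | 3-iodo-L-tyrosine | N[C@@H](Cc1ccc(O)c(I)c1)C(=O)O | starting material
2 | (2S)-2-hydroxy-3-(4-hydroxy-3-iodophenyl)propanoic acid | O[C@@H](Cc1ccc(O)c(I)c1)C(=O)O | intermediate
3 | methyl (2S)-2-hydroxy-3-(4-hydroxy-3-iodophenyl)propanoate | O[C@@H](Cc1ccc(O)c(I)c1)C(=O)OC | intermediate
4 | tributyl(3-methylbut-2-en-1-yl)stannane | CCCC[Sn](CCCC)(CCCC)CC=C(C)C | starting material
5 | methyl (2S)-2-hydroxy-3-[4-hydroxy-3-(3-methylbut-2-en-1-yl)phenyl]propanoate | O[C@@H](Cc1ccc(O)c(CC=C(C)C)c1)C(=O)OC | intermediate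
6 | methyl (2S)-3-[4-(tert-butyldimethylsilyloxy)-3-(3-methylbut-2-en-1-yl)phenyl]-2-hydroxypropanoate | O[C@@H](Cc1ccc(O[Si](C)(C)C(C)(C)C)c(CC=C(C)C)c1)C(=O)OC | intermediate
7 | methyl (2S)-3-{4-(tert-butyldimethylsilyloxy)-3-[((2R)-3,3-dimethyloxiran-2-yl)methyl]phenyl}-2-hydroxypropanoate | O[C@@H](Cc1ccc(O[Si](C)(C)C(C)(C)C)c(C[C@H]2OC2(C)C)c1)C(=O)OC | intermediate
8 | methyl (2S)-3-{3-[((2R)-3,3-dimethyloxiran-2-yl)methyl]-4-hydroxyphenyl}-2-hydroxypropanoate | O[C@@H](Cc1ccc(O)c(C[C@H]2OC2(C)C)c1)C(=O)OC | intermediate
9 | methyl (2S)-2-hydroxy-3-[(2S)-2-(2-hydroxypropan-2-yl)-2,3-dihydro-1-benzofuran-5-yl]propanoate | O[C@@H](Cc1ccc2c(c1)C[C@@H](C(C)(C)O)O2)C(=O)OC | intermediate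
10 | (2S)-2-hydroxy-3-[(2S)-2-(2-hydroxypropan-2-yl)-2,3-dihydro-1-benzofuran-5-yl]propanoic acid | O[C@@H](Cc1ccc2c(c1)C[C@@H](C(C)(C)O)O2)C(=O)O | intermediate
11 | pivalaldehyde (2,2-dimethylpropanal) | CC(C)(C)C=O | starting material
12 | triethylsilyl (2S)-2-(triethylsilyloxy)-3-{(2S)-2-[2-(triethylsilyloxy)propan-2-yl]-2,3-dihydro-1-benzofuran-5-yl}propanoate | CC[Si](CC)(CC)O[C@@H](Cc1ccc2c(c1)C[C@@H](C(C)(C)O[Si](CC)(CC)CC)O2)C(=O)O[Si](CC)(CC)CC | intermediate
13 | (2S,5S)-2-tert-butyl-5-({(2S)-2-[2-(triethylsilyloxy)propan-2-yl]-2,3-dihydro-1-benzofuran-5-yl}methyl)-1,3-dioxolan-4-one | O=C1O[C@@H](C(C)(C)C)O[C@H]1Cc1ccc2c(c1)C[C@@H](C(C)(C)O[Si](CC)(CC)CC)O2 | intermediate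
14 | 4-(benzyloxy)benzaldehyde | O=Cc1ccc(OCc2ccccc2)cc1 | starting material
15 | (2S,5R)-5-{[4-(benzyloxy)phenyl](hydroxy)methyl}-2-tert-butyl-5-({(2S)-2-[2-(triethylsilyloxy)propan-2-yl]-2,3-dihydro-1-benzofuran-5-yl}methyl)-1,3-dioxolan-4-one (carbinol epimers) | O=C1O[C@@H](C(C)(C)C)O[C@]1(Cc1ccc2c(c1)C[C@@H](C(C)(C)O[Si](CC)(CC)CC)O2)C(O)c1ccc(OCc2ccccc2)cc1 | intermediate
16 | methyl (2R)-3-[4-(benzyloxy)phenyl]-2,3-dihydroxy-2-({(2S)-2-[2-(triethylsilyloxy)propan-2-yl]-2,3-dihydro-1-benzofuran-5-yl}methyl)propanoate (C3 epimers) | COC(=O)[C@@](O)(Cc1ccc2c(c1)C[C@@H](C(C)(C)O[Si](CC)(CC)CC)O2)C(O)c1ccc(OCc2ccccc2)cc1 | intermediate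
17 | methyl (2R)-3-[4-(benzyloxy)phenyl]-2-hydroxy-3-oxo-2-({(2S)-2-[2-(triethylsilyloxy)propan-2-yl]-2,3-dihydro-1-benzofuran-5-yl}methyl)propanoate | COC(=O)[C@@](O)(Cc1ccc2c(c1)C[C@@H](C(C)(C)O[Si](CC)(CC)CC)O2)C(=O)c1ccc(OCc2ccccc2)cc1 | intermediate
18 | triethyl phosphonoacetate | CCOC(=O)CP(=O)(OCC)OCC | starting material
19 | ethyl 2-diazo-2-(diethoxyphosphoryl)acetate | CCOC(=O)C(=[N+]=[N-])P(=O)(OCC)OCC | intermediate
20 | benzyl alcohol | OCc1ccccc1 | starting material
21 | ethyl 2-(benzyloxy)-2-(diethoxyphosphoryl)acetate (racemic) | CCOC(=O)C(OCc1ccccc1)P(=O)(OCC)OCC | intermediate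
22 | 2-(benzyloxy)-2-(diethoxyphosphoryl)acetic acid (racemic) | OC(=O)C(OCc1ccccc1)P(=O)(OCC)OCC | intermediate
23 | methyl (2R)-2-{[2-(benzyloxy)-2-(diethoxyphosphoryl)acetyl]oxy}-3-[4-(benzyloxy)phenyl]-3-oxo-2-({(2S)-2-[2-(triethylsilyloxy)propan-2-yl]-2,3-dihydro-1-benzofuran-5-yl}methyl)propanoate (mixture at the phosphonate carbon) | COC(=O)[C@@](OC(=O)C(OCc1ccccc1)P(=O)(OCC)OCC)(Cc1ccc2c(c1)C[C@@H](C(C)(C)O[Si](CC)(CC)CC)O2)C(=O)c1ccc(OCc2ccccc2)cc1 | intermediate
24 | methyl (2R)-4-(benzyloxy)-3-[4-(benzyloxy)phenyl]-5-oxo-2-({(2S)-2-[2-(triethylsilyloxy)propan-2-yl]-2,3-dihydro-1-benzofuran-5-yl}methyl)-2,5-dihydrofuran-2-carboxylate | COC(=O)[C@]1(Cc2ccc3c(c2)C[C@@H](C(C)(C)O[Si](CC)(CC)CC)O3)OC(=O)C(OCc2ccccc2)=C1c1ccc(OCc2ccccc2)cc1 | intermediate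
25 | methyl (2R)-4-(benzyloxy)-3-[4-(benzyloxy)phenyl]-2-{[(2S)-2-(2-hydroxypropan-2-yl)-2,3-dihydro-1-benzofuran-5-yl]methyl}-5-oxo-2,5-dihydrofuran-2-carboxylate | COC(=O)[C@]1(Cc2ccc3c(c2)C[C@@H](C(C)(C)O)O3)OC(=O)C(OCc2ccccc2)=C1c1ccc(OCc2ccccc2)cc1 | intermediate
26 | methyl (2R)-4-hydroxy-3-(4-hydroxyphenyl)-2-{[(2S)-2-(2-hydroxypropan-2-yl)-2,3-dihydro-1-benzofuran-5-yl]methyl}-5-oxo-2,5-dihydrofuran-2-carboxylate | COC(=O)[C@]1(Cc2ccc3c(c2)C[C@@H](C(C)(C)O)O3)OC(=O)C(O)=C1c1ccc(O)cc1 | target

## Step count and least certain steps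

Total step count: 17 (14 in the main line, 3 for phosphono acid 22).
Longest linear sequence: 14 steps, from 1 through steps 1–10 and 14–17.

**Step 8 (key step).** The lithium enolate of a 5-arylmethyl dioxolanone may decompose before it is trapped, and the lithium aldolate may revert by retro-aldol cleavage or transfer the acyl group on warming, so that conversion and not facial selectivity becomes the limit. Fallback: dioxolanone 13 is converted with LiN(iPr)2 and Me3SiCl at −78 °C into the silyl ketene acetal (2S)-2-tert-butyl-5-({(2S)-2-[2-(triethylsilyloxy)propan-2-yl]-2,3-dihydro-1-benzofuran-5-yl}methyl)-4-(trimethylsilyloxy)-1,3-dioxole F1. This is combined with aldehyde 14 under BF3·OEt2 in CH2Cl2 at −78 °C in a Mukaiyama aldol addition. The nucleophile is then neutral, no free aldolate is formed, and the tert-butyl group still directs attack to the same face. The route is rejoined at 15.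

**Step 14.** Acylation of the tertiary hydroxyl, which is flanked by a ketone, an ester and a benzyl group, may be too slow, so that N-acylurea formation or base-induced alpha-ketol rearrangement takes over. Fallback: ketol 17 is treated with the lithium enolate of methyl 2-(benzyloxy)acetate (LiN(SiMe3)2, THF, −78 °C, two equivalents). Addition to the ketone and spontaneous lactonisation of the C5 alkoxide onto the new ester give the hydroxy lactone methyl (2R)-4-(benzyloxy)-3-[4-(benzyloxy)phenyl]-3-hydroxy-5-oxo-2-({(2S)-2-[2-(triethylsilyloxy)propan-2-yl]-2,3-dihydro-1-benzofuran-5-yl}methyl)oxolane-2-carboxylate F2. Dehydration of its tertiary benzylic alcohol with SOCl2 and pyridine rejoins the route at 24. No tertiary alcohol has to be acylated intermolecularly.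

**Step 15.** Olefination of the hindered, electron-rich aryl ketone may stall, leaving time for the phosphonate carbanion to attack the C5 methyl ester or for the acyloxy group to be lost. Fallback: ketol 17 is acylated through its lithium alkoxide with the small 2-(benzyloxy)acetyl chloride to give methyl (2R)-2-{[2-(benzyloxy)acetyl]oxy}-3-[4-(benzyloxy)phenyl]-3-oxo-2-({(2S)-2-[2-(triethylsilyloxy)propan-2-yl]-2,3-dihydro-1-benzofuran-5-yl}methyl)propanoate F3. Its more reactive ester enolate (LiN(SiMe3)2, THF, −78 °C) closes by intramolecular aldol addition to the same hydroxy lactone F2, which is dehydrated as above. The route is rejoined at 24.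

**Step 7.** Silylation of the hindered tertiary hydroxyl may be incomplete before the acetalisation, residual base may quench the silyl triflate catalyst, or the bulkier triethylsilyl groups may erode the cis preference. Fallback: acid 10 and pivalaldehyde 11 are condensed under TsOH catalysis in refluxing pentane with azeotropic removal of water. This gives (2S,5S)-2-tert-butyl-5-{[(2S)-2-(2-hydroxypropan-2-yl)-2,3-dihydro-1-benzofuran-5-yl]methyl}-1,3-dioxolan-4-one F4 under thermodynamic control. It is then silylated with Et3SiOTf and 2,6-lutidine at −78 °C, and the route is rejoined at 13.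

**Step 9.** Methoxide may deprotonate the benzylic carbinol and trigger retro-aldol loss of the C4–C5 bond before or after the acetal opens. Fallback: adduct 15 is first silylated (Et3SiCl, imidazole, DMAP) to the bis-silyl ether (2S,5R)-5-{[4-(benzyloxy)phenyl](triethylsilyloxy)methyl}-2-tert-butyl-5-({(2S)-2-[2-(triethylsilyloxy)propan-2-yl]-2,3-dihydro-1-benzofuran-5-yl}methyl)-1,3-dioxolan-4-one F5, which has no hydroxyl beta to the quaternary carbon. Methanolysis with NaOMe gives methyl (2R)-3-[4-(benzyloxy)phenyl]-2-hydroxy-3-(triethylsilyloxy)-2-({(2S)-2-[2-(triethylsilyloxy)propan-2-yl]-2,3-dihydro-1-benzofuran-5-yl}methyl)propanoate F6. The secondary silyl ether is then removed selectively with pyridinium p-toluenesulfonate in MeOH at 0 °C, and the route is rejoined at 16.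

## Further compounds

F1 | step 8 | (2S)-2-tert-butyl-5-({(2S)-2-[2-(triethylsilyloxy)propan-2-yl]-2,3-dihydro-1-benzofuran-5-yl}methyl)-4-(trimethylsilyloxy)-1,3-dioxole | C[Si](C)(C)OC1=C(Cc2ccc3c(c2)C[C@@H](C(C)(C)O[Si](CC)(CC)CC)O3)O[C@H](C(C)(C)C)O1
F2 | step 14 | methyl (2R)-4-(benzyloxy)-3-[4-(benzyloxy)phenyl]-3-hydroxy-5-oxo-2-({(2S)-2-[2-(triethylsilyloxy)propan-2-yl]-2,3-dihydro-1-benzofuran-5-yl}methyl)oxolane-2-carboxylate (mixture at C3 and C4) | COC(=O)[C@]1(Cc2ccc3c(c2)C[C@@H](C(C)(C)O[Si](CC)(CC)CC)O3)OC(=O)C(OCc2ccccc2)C1(O)c1ccc(OCc2ccccc2)cc1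
F3 | step 15 | methyl (2R)-2-{[2-(benzyloxy)acetyl]oxy}-3-[4-(benzyloxy)phenyl]-3-oxo-2-({(2S)-2-[2-(triethylsilyloxy)propan-2-yl]-2,3-dihydro-1-benzofuran-5-yl}methyl)propanoate | COC(=O)[C@@](OC(=O)COCc1ccccc1)(Cc1ccc2c(c1)C[C@@H](C(C)(C)O[Si](CC)(CC)CC)O2)C(=O)c1ccc(OCc2ccccc2)cc1
F4 | step 7 | (2S,5S)-2-tert-butyl-5-{[(2S)-2-(2-hydroxypropan-2-yl)-2,3-dihydro-1-benzofuran-5-yl]methyl}-1,3-dioxolan-4-one | O=C1O[C@@H](C(C)(C)C)O[C@H]1Cc1ccc2c(c1)C[C@@H](C(C)(C)O)O2
F5 | step 9 | (2S,5R)-5-{[4-(benzyloxy)phenyl](triethylsilyloxy)methyl}-2-tert-butyl-5-({(2S)-2-[2-(triethylsilyloxy)propan-2-yl]-2,3-dihydro-1-benzofuran-5-yl}methyl)-1,3-dioxolan-4-one (carbinol epimers) | O=C1O[C@@H](C(C)(C)C)O[C@]1(Cc1ccc2c(c1)C[C@@H](C(C)(C)O[Si](CC)(CC)CC)O2)C(O[Si](CC)(CC)CC)c1ccc(OCc2ccccc2)cc1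
F6 | step 9 | methyl (2R)-3-[4-(benzyloxy)phenyl]-2-hydroxy-3-(triethylsilyloxy)-2-({(2S)-2-[2-(triethylsilyloxy)propan-2-yl]-2,3-dihydro-1-benzofuran-5-yl}methyl)propanoate (C3 epimers) | COC(=O)[C@@](O)(Cc1ccc2c(c1)C[C@@H](C(C)(C)O[Si](CC)(CC)CC)O2)C(O[Si](CC)(CC)CC)c1ccc(OCc2ccccc2)cc1
A1 | alternative 1 | methyl (2R)-4-(benzyloxy)-3-[4-(benzyloxy)phenyl]-2-({4-hydroxy-3-[(2E)-4-(methoxycarbonyloxy)-3-methylbut-2-en-1-yl]phenyl}methyl)-5-oxo-2,5-dihydrofuran-2-carboxylate | COC(=O)[C@]1(Cc2ccc(O)c(C/C=C(\C)COC(=O)OC)c2)OC(=O)C(OCc2ccccc2)=C1c1ccc(OCc2ccccc2)cc1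
A2 | alternative 1 | methyl (2R)-4-(benzyloxy)-3-[4-(benzyloxy)phenyl]-5-oxo-2-{[(2S)-2-(prop-1-en-2-yl)-2,3-dihydro-1-benzofuran-5-yl]methyl}-2,5-dihydrofuran-2-carboxylate | COC(=O)[C@]1(Cc2ccc3c(c2)C[C@@H](C(C)=C)O3)OC(=O)C(OCc2ccccc2)=C1c1ccc(OCc2ccccc2)cc1
A3 | alternative 2 | methyl 2-(2-hydroxypropan-2-yl)-1-benzofuran-5-carboxylate | COC(=O)c1ccc2oc(C(C)(C)O)cc2c1
A4 | alternative 2 | methyl (2S)-2-(2-hydroxypropan-2-yl)-2,3-dihydro-1-benzofuran-5-carboxylate | COC(=O)c1ccc2c(c1)C[C@@H](C(C)(C)O)O2
A5 | alternative 3 | methyl 4-(benzyloxy)-3-[4-(benzyloxy)phenyl]-5-oxo-2,5-dihydrofuran-2-carboxylate | COC(=O)C1OC(=O)C(OCc2ccccc2)=C1c1ccc(OCc2ccccc2)cc1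
A6 | alternative 3 | 2-[(2S)-5-(bromomethyl)-2,3-dihydro-1-benzofuran-2-yl]propan-2-ol | BrCc1ccc2c(c1)C[C@@H](C(C)(C)O)O2
A7 | alternative 3 | methyl (2R)-4-(benzyloxy)-3-[4-(benzyloxy)phenyl]-2-{[(2S)-2-(2-hydroxypropan-2-yl)-2,3-dihydro-1-benzofuran-5-yl]methyl}-5-oxo-2,5-dihydrofuran-2-carboxylate | COC(=O)[C@]1(Cc2ccc3c(c2)C[C@@H](C(C)(C)O)O3)OC(=O)C(OCc2ccccc2)=C1c1ccc(OCc2ccccc2)cc1
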